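**Plan**

- Numbering: lactone carbonyl C1, ring alkene C2=C3, ring CH2 C4, ring O–CH C5, chain C6 (OH), C7 (OMe), C8=C9, C10 and C11 (OAc), C12 (CH3).
- Cuts: first C8=C9 (Julia–Kocienski; a C9–C12 sulfone and a C1–C8 lactone aldehyde), then the two ring bonds C4–C5 and O–C1.
- Enabling feature: the ring O–C1(=O)–C2=C3–C4–C5 is the oxidised form of a 2-methoxy-5,6-dihydro-2H-pyran, which is the hetero-Diels–Alder adduct of a C5 aldehyde (carrying C6–C8) and 1-methoxybutadiene (C1–C4).
- Forward order: glucose-derived C5–C8 aldehyde, ring closed by the cycloaddition, acetal oxidised to the lactone, C8 unveiled as aldehyde, C9–C12 joined, acetonide exchanged for two acetates, C6 desilylated.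
- Stereochemistry: C6 and C7 from D-glucose (its C4 and C5); C5 from the chiral chromium catalyst matched with Felkin–Anh control; C10 and C11 from L-threonine (C2 with retention, C3); C8=C9 (E) from the olefination.

Key step: step 5

Assumption 1: the sense of induction of the chromium catalyst is carried over from simple alkoxyacetaldehydes, for which the (1R,2S)-aminoindanol complex is taken to give the (2S,6R) cis adduct; the (1S,2R) complex is therefore used to reach the Si face of aldehyde 7.
Assumption 2: 1 is used as the commercial anomeric mixture with the (R)-ethylidene group; the uncontrolled centres of the non-isolated compounds 6 (ozonide carbon) and 10 (lactol carbon) are left undefined.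

**Route**

Step 1
Reactants: 1 4,6-O-ethylidene-D-glucopyranose
Product: 3 2,4-O-ethylidene-D-erythrose, via formate ester 2 (not isolated)
Conditions: NaIO4 (2.1 equiv), H2O, 0–10 °C; neutralised on work-up
Reagents that add atoms: none
Why: Malaprade glycol cleavage cuts C1–C2 and C2–C3 of the pyranose, so glucose C3–C6 remain as the erythrose acetal with its two stereocentres (later C6 and C7) untouched, and the formate left on the former ring oxygen hydrolyses on neutralisation.

Step 2
Reactants: 3 2,4-O-ethylidene-D-erythrose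
Product: 4 (2R,4S,5R)-2-methyl-4-vinyl-1,3-dioxan-5-ol
Conditions: Ph3PCH3Br (3 equiv), KOtBu (3 equiv), THF, 0 °C to rt
Reagents that add atoms: methyltriphenylphosphonium bromide, C[P+](c1ccccc1)(c1ccccc1)c1ccccc1.[Br-]
Why: Wittig methylenation of the free hydroxy aldehyde, a reaction type established for 2,4-O-alkylidene tetroses with excess non-stabilised ylide, masks the formyl group as a vinyl group so that the hydroxyl can be alkylated under basic conditions.

Step 3
Reactants: 4 (2R,4S,5R)-2-methyl-4-vinyl-1,3-dioxan-5-ol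
Product: 5 (2R,4S,5R)-5-methoxy-2-methyl-4-vinyl-1,3-dioxane
Conditions: NaH, MeI, THF, 0 °C to rt
Reagents that add atoms: iodomethane, CI
Why: Williamson etherification of the only free hydroxyl; the acetal and the alkene are inert and no stereocentre is acidic.

Step 4
Reactants: 5 (2R,4S,5R)-5-methoxy-2-methyl-4-vinyl-1,3-dioxane
Product: 7 2,4-O-ethylidene-3-O-methyl-D-erythrose [(2R,4R,5R)-5-methoxy-2-methyl-1,3-dioxane-4-carbaldehyde], via ozonide 6 (not isolated)
Conditions: O3, CH2Cl2, −78 °C (stopped at the end point); then PPh3, −78 °C to rt; used at once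
Reagents that add atoms: ozone, [O-][O+]=O
Why: Ozonolysis with reductive work-up returns the formyl group under neutral, non-epimerising conditions, the alkene reacting far faster than the acetal C–H bonds.

Step 5
Reactants: 7 2,4-O-ethylidene-3-O-methyl-D-erythrose; 8 (E)-1-methoxybuta-1,3-diene
Product: 9 (2R,4S,5R)-5-methoxy-4-[(2S,6R)-6-methoxy-3,6-dihydro-2H-pyran-2-yl]-2-methyl-1,3-dioxane (cis acetal)
Conditions: (L)CrCl (5 mol %; L = C27H29NO2, the dianion of the Schiff base of (1S,2R)-1-amino-2-indanol and 3-(1-adamantyl)-2-hydroxy-5-methylbenzaldehyde; trivalent chromium), powdered 4 Å MS, neat 8 (3 equiv), rt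
Reagents that add atoms: none
Why: The chromium centre binds the aldehyde oxygen of 7 and the diene adds through a concerted, asynchronous endo [4+2] transition state, the unsubstituted diene terminus bonding to the carbonyl carbon (C4–C5) and the carbonyl oxygen to the methoxy-bearing terminus (O–C1); the closest known reaction type is the Schiff-base chromium chloride catalysed hetero-Diels–Alder reaction of 1-methoxybutadiene with α-alkoxy aldehydes. The dihydropyran ring closes in the cycloaddition itself, as an intermolecular [4+2] annulation in which both ring bonds form in one step. C5 is set by the catalyst, whose (1S,2R) enantiomer should direct the diene to the Si face of the carbonyl, the same face that Felkin–Anh attack anti to the dioxane C–O bond prefers, so the pair is matched and the C5 oxygen should come out anti to the C6 oxygen. The acetal carbon C1 is set by the endo geometry (methoxy cis to the C5 substituent) and is erased in step 6. Regioselectivity follows from the polarisation of the 1-methoxydiene, and neither epimerisation at C6 nor β-elimination of methoxide is expected because the medium is neutral and free of base.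

Step 6
Reactants: 9 cis methyl acetal
Product: 11 (6S)-6-[(2R,4S,5R)-5-methoxy-2-methyl-1,3-dioxan-4-yl]-5,6-dihydro-2H-pyran-2-one, via lactol 10 (not isolated)
Conditions: CrO3, H2SO4, H2O, acetone, 0 °C
Reagents that add atoms: water, O
Why: Jones oxidation: the aqueous acid hydrolyses the labile allylic methyl acetal to the lactol, which hexavalent chromium oxidises at once to the α,β-unsaturated δ-lactone, while the ethylidene dioxane and the methyl ether withstand the short exposure at 0 °C.

Step 7
Reactants: 11 ethylidene lactone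
Product: 12 (6S)-6-[(1S,2R)-1,3-dihydroxy-2-methoxypropyl]-5,6-dihydro-2H-pyran-2-one
Conditions: TFA/H2O (9:1), 0 °C to rt; evaporation
Reagents that add atoms: none
Why: Acid-catalysed acetal hydrolysis: the strong aqueous acid cleaves the robust ethylidene dioxane, acetaldehyde leaves on evaporation, and the unsaturated lactone and the methyl ether are stable to acid.

Step 8
Reactants: 12 diol lactone
Product: 13 (6S)-6-[(1S,2R)-1,3-bis(tert-butyldimethylsilyloxy)-2-methoxypropyl]-5,6-dihydro-2H-pyran-2-one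
Conditions: TBSOTf (2.5 equiv), 2,6-lutidine, CH2Cl2, −78 to −20 °C
Reagents that add atoms: tert-butyldimethylsilyl triflate, CC(C)(C)[Si](C)(C)OS(=O)(=O)C(F)(F)F
Why: Silyl triflate silylation protects both hydroxyls, the hindered C6 hydroxyl needing the triflate, and the weak hindered base should not enolise the lactone at low temperature.

Step 9
Reactants: 13 bis-silyl ether
Product: 14 (6S)-6-[(1S,2R)-1-(tert-butyldimethylsilyloxy)-3-hydroxy-2-methoxypropyl]-5,6-dihydro-2H-pyran-2-one
Conditions: HF·pyridine, pyridine, THF, 0 °C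
Reagents that add atoms: none
Why: Selective desilylation: buffered HF·pyridine removes the unhindered primary silyl ether much faster than the flanked secondary one at C6.

Step 10
Reactants: 14 primary alcohol
Product: 15 C8 aldehyde, (2S,3S)-3-(tert-butyldimethylsilyloxy)-2-methoxy-3-[(2S)-6-oxo-3,6-dihydro-2H-pyran-2-yl]propanal
Conditions: Dess–Martin periodinane, CH2Cl2, 0 °C to rt; used at once
Reagents that add atoms: none
Why: Dess–Martin oxidation of the primary alcohol under neutral conditions should give the α-methoxy aldehyde without epimerisation at C7 or β-elimination of the silyloxy group.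

Step 11
Reactants: 16 L-threonine
Product: 17 (2S,3R)-2,3-dihydroxybutanoic acid
Conditions: NaNO2, 1 M aq. H2SO4, 0 °C to rt
Reagents that add atoms: water, O
Why: Diazotisation of the α-amino acid with net retention: the carboxylate displaces N2 to an α-lactone that water opens, a double inversion that keeps the (2S) configuration while C3 is untouched.

Step 12
Reactants: 17 (2S,3R)-2,3-dihydroxybutanoic acid
Product: 18 methyl (4S,5R)-2,2,5-trimethyl-1,3-dioxolane-4-carboxylate
Conditions: 2,2-dimethoxypropane, MeOH, TsOH·H2O (cat.), reflux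
Reagents that add atoms: 2,2-dimethoxypropane, COC(C)(C)OC; methanol, CO
Why: Fischer esterification and acetonide formation by acid-catalysed ketal exchange in one operation, as practised for tartaric acid; the threo diol gives the trans-dioxolane.

Step 13
Reactants: 18 acetonide ester
Product: 19 [(4R,5R)-2,2,5-trimethyl-1,3-dioxolan-4-yl]methanol
Conditions: LiAlH4, THF, 0 °C
Reagents that add atoms: none
Why: Hydride reduction of the ester to the primary alcohol; the dioxolane is inert and no stereocentre is affected.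

Step 14
Reactants: 19 acetonide alcohol
Product: 20 1-phenyl-5-({[(4S,5R)-2,2,5-trimethyl-1,3-dioxolan-4-yl]methyl}sulfanyl)-1H-tetrazole
Conditions: 1-phenyl-1H-tetrazole-5-thiol, PPh3, DIAD, THF, 0 °C to rt
Reagents that add atoms: 1-phenyl-1H-tetrazole-5-thiol, Sc1nnnn1-c1ccccc1
Why: Mitsunobu thioetherification: the acidic tetrazole thiol displaces the activated primary hydroxyl, with no stereocentre involved.

Step 15
Reactants: 20 sulfide
Product: 21 1-phenyl-5-({[(4S,5R)-2,2,5-trimethyl-1,3-dioxolan-4-yl]methyl}sulfonyl)-1H-tetrazole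
Conditions: 30% aq. H2O2, (NH4)6Mo7O24·4H2O (cat.), EtOH, 0 °C to rt
Reagents that add atoms: hydrogen peroxide, OO
Why: Molybdate-catalysed peroxide oxidation of the sulfide to the sulfone; the weakly acidic medium leaves the acetonide intact.

Step 16
Reactants: 15 C8 aldehyde; 21 C9–C12 sulfone
Product: 22 (6S)-6-{(1S,2R,3E)-1-(tert-butyldimethylsilyloxy)-2-methoxy-4-[(4R,5R)-2,2,5-trimethyl-1,3-dioxolan-4-yl]but-3-en-1-yl}-5,6-dihydro-2H-pyran-2-one
Conditions: KN(SiMe3)2 (1.2 equiv) added to 15 and 21 (1.3 equiv), DME, −60 °C to rt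
Reagents that add atoms: none
Why: Julia–Kocienski olefination: the metallated phenyltetrazolyl sulfone adds to the aldehyde, and Smiles rearrangement with loss of SO2 and tetrazolate gives the alkene, the potassium counter-ion in DME favouring the (E)-isomer; forming the anion in the presence of the aldehyde at low temperature is meant to outrun β-elimination of the acetonide oxygen and attack on the base-sensitive lactone.

Step 17
Reactants: 22 acetonide
Product: 23 (6S)-6-[(1S,2R,3E,5R,6R)-1-(tert-butyldimethylsilyloxy)-5,6-dihydroxy-2-methoxyhept-3-en-1-yl]-5,6-dihydro-2H-pyran-2-one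
Conditions: PPTS, MeOH, 45 °C
Reagents that add atoms: none
Why: Acid-catalysed transketalisation to methanol removes the acetonide, while the hindered secondary silyl ether, much slower to solvolyse, should stay in place.

Step 18
Reactants: 23 diol
Product: 24 (6S)-6-[(1S,2R,3E,5R,6R)-5,6-diacetoxy-1-(tert-butyldimethylsilyloxy)-2-methoxyhept-3-en-1-yl]-5,6-dihydro-2H-pyran-2-one
Conditions: Ac2O, pyridine, DMAP (cat.), CH2Cl2, 0 °C to rt
Reagents that add atoms: acetic anhydride, CC(=O)OC(C)=O
Why: DMAP-catalysed acylation of the two secondary hydroxyls; the C6 oxygen is still silylated, so only C10 and C11 are acetylated.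

Step 19
Reactants: 24 silyl ether diacetate
Product: 25 (6S)-6-[(1S,2R,3E,5R,6R)-5,6-diacetoxy-1-hydroxy-2-methoxyhept-3-en-1-yl]-5,6-dihydro-2H-pyran-2-one (target)
Conditions: HF·pyridine, THF, 0 °C to rt
Reagents that add atoms: none
Why: Fluoride-mediated desilylation under slightly acidic conditions should free the C6 hydroxyl without acetyl migration, acetate hydrolysis or opening of the lactone.

**Compound list**

1 | 4,6-O-ethylidene-D-glucopyranose | C[C@@H]1OC[C@H]2OC(O)[C@H](O)[C@@H](O)[C@@H]2O1 | starting material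
2 | 3-O-formyl-2,4-O-ethylidene-D-erythrose | O=CO[C@@H]1CO[C@@H](C)O[C@H]1C=O | intermediate
3 | 2,4-O-ethylidene-D-erythrose | O[C@@H]1CO[C@@H](C)O[C@H]1C=O | intermediate
4 | (2R,4S,5R)-2-methyl-4-vinyl-1,3-dioxan-5-ol | O[C@@H]1CO[C@@H](C)O[C@H]1C=C | intermediate
5 | (2R,4S,5R)-5-methoxy-2-methyl-4-vinyl-1,3-dioxane | CO[C@@H]1CO[C@@H](C)O[C@H]1C=C | intermediate
6 | ozonide of 5 (3-substituted 1,2,4-trioxolane) | CO[C@@H]1CO[C@@H](C)O[C@H]1C2OCOO2 | intermediate
7 | 2,4-O-ethylidene-3-O-methyl-D-erythrose | CO[C@@H]1CO[C@@H](C)O[C@H]1C=O | intermediate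
8 | (E)-1-methoxybuta-1,3-diene | CO/C=C/C=C | starting material
9 | (2R,4S,5R)-5-methoxy-4-[(2S,6R)-6-methoxy-3,6-dihydro-2H-pyran-2-yl]-2-methyl-1,3-dioxane | CO[C@@H]1CO[C@@H](C)O[C@H]1[C@@H]2CC=C[C@H](OC)O2 | intermediate
10 | lactol from 9 (6-hydroxy-3,6-dihydro-2H-pyran-2-yl analogue) | CO[C@@H]1CO[C@@H](C)O[C@H]1[C@@H]2CC=CC(O)O2 | intermediate
11 | (6S)-6-[(2R,4S,5R)-5-methoxy-2-methyl-1,3-dioxan-4-yl]-5,6-dihydro-2H-pyran-2-one | CO[C@@H]1CO[C@@H](C)O[C@H]1[C@@H]2CC=CC(=O)O2 | intermediate
12 | (6S)-6-[(1S,2R)-1,3-dihydroxy-2-methoxypropyl]-5,6-dihydro-2H-pyran-2-one | CO[C@H](CO)[C@@H](O)[C@@H]1CC=CC(=O)O1 | intermediate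
13 | (6S)-6-[(1S,2R)-1,3-bis(tert-butyldimethylsilyloxy)-2-methoxypropyl]-5,6-dihydro-2H-pyran-2-one | CO[C@H](CO[Si](C)(C)C(C)(C)C)[C@@H](O[Si](C)(C)C(C)(C)C)[C@@H]1CC=CC(=O)O1 | intermediate
14 | (6S)-6-[(1S,2R)-1-(tert-butyldimethylsilyloxy)-3-hydroxy-2-methoxypropyl]-5,6-dihydro-2H-pyran-2-one | CO[C@H](CO)[C@@H](O[Si](C)(C)C(C)(C)C)[C@@H]1CC=CC(=O)O1 | intermediate
15 | (2S,3S)-3-(tert-butyldimethylsilyloxy)-2-methoxy-3-[(2S)-6-oxo-3,6-dihydro-2H-pyran-2-yl]propanal | CO[C@H](C=O)[C@@H](O[Si](C)(C)C(C)(C)C)[C@@H]1CC=CC(=O)O1 | intermediate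
16 | L-threonine | C[C@@H](O)[C@H](N)C(=O)O | starting material
17 | (2S,3R)-2,3-dihydroxybutanoic acid | C[C@@H](O)[C@H](O)C(=O)O | intermediate
18 | methyl (4S,5R)-2,2,5-trimethyl-1,3-dioxolane-4-carboxylate | COC(=O)[C@H]1OC(C)(C)O[C@@H]1C | intermediate
19 | [(4R,5R)-2,2,5-trimethyl-1,3-dioxolan-4-yl]methanol | OC[C@H]1OC(C)(C)O[C@@H]1C | intermediate
20 | 1-phenyl-5-({[(4S,5R)-2,2,5-trimethyl-1,3-dioxolan-4-yl]methyl}sulfanyl)-1H-tetrazole | S(C[C@H]1OC(C)(C)O[C@@H]1C)c2nnnn2-c3ccccc3 | intermediate
21 | 1-phenyl-5-({[(4S,5R)-2,2,5-trimethyl-1,3-dioxolan-4-yl]methyl}sulfonyl)-1H-tetrazole | O=S(=O)(C[C@H]1OC(C)(C)O[C@@H]1C)c2nnnn2-c3ccccc3 | intermediate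
22 | (6S)-6-{(1S,2R,3E)-1-(tert-butyldimethylsilyloxy)-2-methoxy-4-[(4R,5R)-2,2,5-trimethyl-1,3-dioxolan-4-yl]but-3-en-1-yl}-5,6-dihydro-2H-pyran-2-one | CO[C@H](/C=C/[C@H]1OC(C)(C)O[C@@H]1C)[C@@H](O[Si](C)(C)C(C)(C)C)[C@@H]2CC=CC(=O)O2 | intermediate
23 | (6S)-6-[(1S,2R,3E,5R,6R)-1-(tert-butyldimethylsilyloxy)-5,6-dihydroxy-2-methoxyhept-3-en-1-yl]-5,6-dihydro-2H-pyran-2-one | CO[C@H](/C=C/[C@@H](O)[C@@H](C)O)[C@@H](O[Si](C)(C)C(C)(C)C)[C@@H]1CC=CC(=O)O1 | intermediate
24 | (6S)-6-[(1S,2R,3E,5R,6R)-5,6-diacetoxy-1-(tert-butyldimethylsilyloxy)-2-methoxyhept-3-en-1-yl]-5,6-dihydro-2H-pyran-2-one | CO[C@H](/C=C/[C@@H](OC(C)=O)[C@@H](C)OC(C)=O)[C@@H](O[Si](C)(C)C(C)(C)C)[C@@H]1CC=CC(=O)O1 | intermediate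
25 | (6S)-6-[(1S,2R,3E,5R,6R)-5,6-diacetoxy-1-hydroxy-2-methoxyhept-3-en-1-yl]-5,6-dihydro-2H-pyran-2-one | CO[C@H](/C=C/[C@@H](OC(C)=O)[C@@H](C)OC(C)=O)[C@@H](O)[C@@H]1CC=CC(=O)O1 | target

**Step count**

Total: 19 steps. Longest linear sequence: 14 steps (steps 1–10 and 16–19, from 1). The sulfone branch (steps 11–15) is 5 steps and joins at step 16.

**Steps most likely to fail**

Step 5. The Lewis-basic dioxane and methoxy oxygens of 7 may chelate chromium and erode catalyst control, giving poor facial selectivity, or the hindered, easily hydrated aldehyde may react sluggishly. The fallback sets out from 7 and replaces the cycloaddition by allylation and ring-closing metathesis. Allylboration with the B-allyldiisopinocampheylborane enantiomer that attacks the Si face, taken as (−)-Ipc2B(allyl) (Et2O, −78 °C; then NaOH/H2O2), again matched with Felkin–Anh control, should give (1S)-1-[(2R,4S,5R)-5-methoxy-2-methyl-1,3-dioxan-4-yl]but-3-en-1-ol F1. Acylation with acryloyl chloride (Et3N, DMAP, CH2Cl2) gives the acrylate F2. Ring-closing metathesis with second-generation Grubbs catalyst (H2IMes)(PCy3)Cl2Ru=CHPh in CH2Cl2 at reflux then closes the unsaturated lactone and returns to the route at 11.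

Step 16. The metallated sulfone may lose the acetonide oxygen by β-elimination, base or carbanion may deprotonate or add to the unsaturated lactone, and C7 may epimerise in the aldehyde. The fallback is a base-free cross-metathesis. From 15, Takai–Lombardo methylenation (Zn, CH2I2, TiCl4, THF, 0 °C) gives the terminal alkene (6S)-6-[(1S,2R)-1-(tert-butyldimethylsilyloxy)-2-methoxybut-3-en-1-yl]-5,6-dihydro-2H-pyran-2-one F3. From 19, Swern oxidation gives (4S,5R)-2,2,5-trimethyl-1,3-dioxolane-4-carbaldehyde F4, and Wittig methylenation (Ph3PCH3Br, KOtBu, THF) gives (4R,5R)-2,2,4-trimethyl-5-vinyl-1,3-dioxolane F5. Cross-metathesis of F3 with excess F5 using second-generation Hoveyda–Grubbs catalyst (H2IMes)Cl2Ru(=CH–C6H4-2-OiPr) in CH2Cl2 at 40 °C should favour the (E)-alkene and returns to the route at 22.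

Step 7. Hydrolysis of the robust ethylidene acetal may stay incomplete, or the forcing acid may open or degrade the lactone diol. The fallback removes the acetal earlier, at the stage of the sturdy alkene 5. Acidic methanolysis (HCl, MeOH, 50 °C) gives (2R,3S)-2-methoxypent-4-ene-1,3-diol F6. Silylation (TBSOTf, 2,6-lutidine) gives the bis-silyl ether F7, and ozonolysis (O3; PPh3) gives (2R,3R)-2,4-bis(tert-butyldimethylsilyloxy)-3-methoxybutanal F8. The same chromium-catalysed cycloaddition with 8, now relying on catalyst control and the polar Felkin–Anh preference of the α-silyloxy aldehyde, gives the cis methyl acetal F9. Mild hydrolysis (PPTS, acetone/H2O) gives the lactol F10, and MnO2 in CH2Cl2 oxidises it to the lactone, returning to the route at 13.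

Further compounds
F1 | step 5 | (1S)-1-[(2R,4S,5R)-5-methoxy-2-methyl-1,3-dioxan-4-yl]but-3-en-1-ol | CO[C@@H]1CO[C@@H](C)O[C@H]1[C@@H](O)CC=C
F2 | step 5 | (1S)-1-[(2R,4S,5R)-5-methoxy-2-methyl-1,3-dioxan-4-yl]but-3-en-1-yl acrylate | CO[C@@H]1CO[C@@H](C)O[C@H]1[C@@H](OC(=O)C=C)CC=C
F3 | step 16 | (6S)-6-[(1S,2R)-1-(tert-butyldimethylsilyloxy)-2-methoxybut-3-en-1-yl]-5,6-dihydro-2H-pyran-2-one | CO[C@H](C=C)[C@@H](O[Si](C)(C)C(C)(C)C)[C@@H]1CC=CC(=O)O1
F4 | step 16 | (4S,5R)-2,2,5-trimethyl-1,3-dioxolane-4-carbaldehyde | O=C[C@H]1OC(C)(C)O[C@@H]1C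
F5 | step 16 | (4R,5R)-2,2,4-trimethyl-5-vinyl-1,3-dioxolane | C=C[C@H]1OC(C)(C)O[C@@H]1C
F6 | step 7 | (2R,3S)-2-methoxypent-4-ene-1,3-diol | CO[C@H](CO)[C@@H](O)C=C
F7 | step 7 | (3S,4R)-3,5-bis(tert-butyldimethylsilyloxy)-4-methoxypent-1-ene | CO[C@H](CO[Si](C)(C)C(C)(C)C)[C@@H](O[Si](C)(C)C(C)(C)C)C=C
F8 | step 7 | (2R,3R)-2,4-bis(tert-butyldimethylsilyloxy)-3-methoxybutanal | CO[C@H](CO[Si](C)(C)C(C)(C)C)[C@@H](O[Si](C)(C)C(C)(C)C)C=O
F9 | step 7 | (2S,6R)-2-[(1S,2R)-1,3-bis(tert-butyldimethylsilyloxy)-2-methoxypropyl]-6-methoxy-3,6-dihydro-2H-pyran | CO[C@H](CO[Si](C)(C)C(C)(C)C)[C@@H](O[Si](C)(C)C(C)(C)C)[C@@H]1CC=C[C@H](OC)O1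
F10 | step 7 | (6S)-6-[(1S,2R)-1,3-bis(tert-butyldimethylsilyloxy)-2-methoxypropyl]-5,6-dihydro-2H-pyran-2-ol | CO[C@H](CO[Si](C)(C)C(C)(C)C)[C@@H](O[Si](C)(C)C(C)(C)C)[C@@H]1CC=CC(O)O1
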